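The synthesis rests on cutting the C8–C9 bond of ring A, where the C7 methylene (C14), C8 and the oxygen-bearing C9 form a 3-methylenecyclohexanol unit (ring B: C1–C5, spiro C6; ring A: C7–C11). A Me2AlCl-promoted type-two carbonyl-ene reaction between an isopropenyl group on C6 and a C9 aldehyde makes this bond, closes ring A, creates the exocyclic alkene and sets C9 in one operation, while the α-bromine of the aldehyde becomes the C10 bromide. The precursor is a ring B cyclohexane from trans-limonene oxide carrying the C2 chlorine, a silyl-protected C3 carbinol and, on quaternary C6, the isopropenyl group and a CMe2–CHBr–CHO chain. The C3 bromide is installed last.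

Key step: step 11

Assumption: 1 is used as the pure trans diastereomer, because the cis epoxide of the commercial mixture would open at the tertiary carbon and give the regioisomeric chlorohydrin.

Step 1
Reactants: 1 (+)-trans-limonene 1,2-oxide [(1S,2R,4R)-1,2-epoxy-p-menth-8-ene]
Product: 2 (1S,2S,4R)-2-chloro-1-methyl-4-(prop-1-en-2-yl)cyclohexan-1-ol
Conditions: LiCl, AcOH, THF, 25 °C
Reagents that add atoms: lithium chloride [Li+].[Cl-]
Why: Acetic acid activates the epoxide and chloride attacks the secondary carbon C2 in an SN2 opening along the trans-diaxial path of the chair that keeps the isopropenyl group equatorial (Fürst–Plattner rule), so C2 is inverted to the chloride while the tertiary C3 oxygen stays on its original face.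

Step 2
Reactants: 2 (1S,2S,4R)-2-chloro-1-methyl-4-(prop-1-en-2-yl)cyclohexan-1-ol
Product: 3 {[(1S,2S,4R)-2-chloro-1-methyl-4-(prop-1-en-2-yl)cyclohexyl]oxy}triethylsilane
Conditions: Et3SiOTf, 2,6-lutidine, CH2Cl2, 0 → 25 °C
Reagents that add atoms: triethylsilyl trifluoromethanesulfonate CC[Si](CC)(CC)OS(=O)(=O)C(F)(F)F
Why: A silyl triflate with 2,6-lutidine silylates even a hindered tertiary alcohol, and the resulting ether removes the acidic proton and blocks re-closure to the epoxide in later steps (silyl ether protection).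

Step 3
Reactants: 3 {[(1S,2S,4R)-2-chloro-1-methyl-4-(prop-1-en-2-yl)cyclohexyl]oxy}triethylsilane
Product: 5 1-[(1R,3S,4S)-3-chloro-4-methyl-4-(triethylsilyloxy)cyclohexyl]ethan-1-one, via ozonide 4 (not isolated)
Conditions: O3, CH2Cl2, −78 °C; then PPh3, −78 → 25 °C
Reagents that add atoms: ozone [O-][O+]=O
Why: Ozonolysis with reductive work-up cleaves the only alkene to the methyl ketone and leaves chloride and silyl ether untouched; the C6 centre is carried unchanged and loses its role in step 4.

Step 4
Reactants: 5 1-[(1R,3S,4S)-3-chloro-4-methyl-4-(triethylsilyloxy)cyclohexyl]ethan-1-one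
Product: 6 triethyl({(1S,2S)-2-chloro-1-methyl-4-[1-(trimethylsilyloxy)ethylidene]cyclohexyl}oxy)silane (mixture of double-bond isomers)
Conditions: Me3SiCl, NaI, Et3N, MeCN, 25 °C
Reagents that add atoms: chlorotrimethylsilane C[Si](C)(C)Cl
Why: Iodotrimethylsilane formed in situ with Et3N gives silyl enol ethers under equilibrating conditions, so the tetrasubstituted exocyclic isomer should dominate over the terminal one (thermodynamic enol silylation), and no free enolate is formed that could displace the C2 chloride.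

Step 5
Reactants: 7 2-methylbut-3-yn-2-ol
Product: 8 Co2(CO)6 complex of 2-methylbut-3-yn-2-ol [Co2(CO)6(μ-HC≡CCMe2OH)]
Conditions: Co2(CO)8, CH2Cl2, 25 °C
Reagents that add atoms: dicobalt octacarbonyl O=C=[Co](=C=O)(=C=O)(=C=O)[Co](=C=O)(=C=O)(=C=O)=C=O
Why: A terminal alkyne displaces two carbonyl ligands of Co2(CO)8 at room temperature to give the stable bridged Co2(CO)6 alkyne complex, which is the standard precursor of a cobalt-stabilised propargylic cation.

Step 6
Reactants: 6 triethyl({(1S,2S)-2-chloro-1-methyl-4-[1-(trimethylsilyloxy)ethylidene]cyclohexyl}oxy)silane; 8 Co2(CO)6 complex of 2-methylbut-3-yn-2-ol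
Product: 9 Co2(CO)6 complex of 1-[(1S,3S,4S)-3-chloro-4-methyl-1-(2-methylbut-3-yn-2-yl)-4-(triethylsilyloxy)cyclohexyl]ethan-1-one
Conditions: BF3·OEt2 (added last), CH2Cl2, −78 → −20 °C
Reagents that add atoms: none
Why: BF3 ionises the cobalt-stabilised tertiary propargylic alcohol and the non-rearranging cation is captured by the enol silane at C6 (Nicholas reaction, which tolerates the formation of adjacent quaternary carbons); the ring should react from the chair with equatorial C3 methyl and anti-diaxial C2–Cl and C3–OSiEt3, whose axial chlorine blocks the lower face, so the bulky cation should enter equatorially on the face of the C3 oxygen and set C6.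

Step 7
Reactants: 9 Co2(CO)6 complex of 1-[(1S,3S,4S)-3-chloro-4-methyl-1-(2-methylbut-3-yn-2-yl)-4-(triethylsilyloxy)cyclohexyl]ethan-1-one
Product: 10 1-[(1S,3S,4S)-3-chloro-4-methyl-1-(2-methylbut-3-yn-2-yl)-4-(triethylsilyloxy)cyclohexyl]ethan-1-one
Conditions: (NH4)2Ce(NO3)6, Et3N, acetone, −30 → 0 °C
Reagents that add atoms: none
Why: Oxidation of the cobalt cluster by tetravalent cerium releases the free alkyne under buffered conditions that leave ketone, chloride and tertiary silyl ether untouched (oxidative decomplexation).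

Step 8
Reactants: 10 1-[(1S,3S,4S)-3-chloro-4-methyl-1-(2-methylbut-3-yn-2-yl)-4-(triethylsilyloxy)cyclohexyl]ethan-1-one
Product: 11 {[(1S,2S,4R)-2-chloro-1-methyl-4-(2-methylbut-3-yn-2-yl)-4-(prop-1-en-2-yl)cyclohexyl]oxy}triethylsilane
Conditions: Zn, CH2Br2, TiCl4, THF (reagent aged at 5 °C); then 10, CH2Cl2, 25 °C
Reagents that add atoms: dibromomethane BrCBr
Why: The non-basic CH2(ZnBr)2–TiCl4 reagent methylenates hindered and enolisable ketones where phosphorus ylides fail (Takai–Lombardo methylenation), and neither the terminal alkyne nor the secondary chloride should react.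

Step 9
Reactants: 11 {[(1S,2S,4R)-2-chloro-1-methyl-4-(2-methylbut-3-yn-2-yl)-4-(prop-1-en-2-yl)cyclohexyl]oxy}triethylsilane
Product: 13 3-[(1R,3S,4S)-3-chloro-4-methyl-1-(prop-1-en-2-yl)-4-(triethylsilyloxy)cyclohexyl]-3-methylbutanal, via alkenylborane 12 (not isolated)
Conditions: (c-C6H11)2BH (from BH3·SMe2 and cyclohexene), THF, 0 → 25 °C; then 30% H2O2, pH 7 phosphate buffer, 0 → 25 °C
Reagents that add atoms: dicyclohexylborane B(C1CCCCC1)C1CCCCC1 (boron only in 12); hydrogen peroxide OO
Why: The bulky dialkylborane adds once and anti-Markovnikov to the terminal alkyne far faster than to the neopentyl-type 1,1-disubstituted alkene, and buffered peroxide oxidation of the alkenylborane gives the enol that tautomerises to the aldehyde (hydroboration–oxidation).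

Step 10
Reactants: 13 3-[(1R,3S,4S)-3-chloro-4-methyl-1-(prop-1-en-2-yl)-4-(triethylsilyloxy)cyclohexyl]-3-methylbutanal
Product: 14 (2R)-2-bromo-3-[(1R,3S,4S)-3-chloro-4-methyl-1-(prop-1-en-2-yl)-4-(triethylsilyloxy)cyclohexyl]-3-methylbutanal
Conditions: (R)-2-{bis[3,5-bis(trifluoromethyl)phenyl](trimethylsilyloxy)methyl}pyrrolidine (20 mol %), PhCO2H (20 mol %), 4,4-dibromo-2,6-di-tert-butylcyclohexa-2,5-dien-1-one, CH2Cl2/pentane, −24 °C; crude product used directly
Reagents that add atoms: 4,4-dibromo-2,6-di-tert-butylcyclohexa-2,5-dien-1-one CC(C)(C)C1=CC(Br)(Br)C=C(C(C)(C)C)C1=O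
Why: The (R)-diarylprolinol silyl ether forms the E-enamine and shields one of its faces, so the bromodienone delivers bromine to the other and sets C10 as R under catalyst control (organocatalytic enantioselective α-bromination of aldehydes), while the quaternary C11 excludes elimination and slows enolisation of the product.

Step 11
Reactants: 14 (2R)-2-bromo-3-[(1R,3S,4S)-3-chloro-4-methyl-1-(prop-1-en-2-yl)-4-(triethylsilyloxy)cyclohexyl]-3-methylbutanal
Product: 15 (2S,3S,6R,9S,10R)-10-bromo-2-chloro-3,11,11-trimethyl-7-methylidene-3-(triethylsilyloxy)spiro[5.5]undecan-9-ol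
Conditions: Me2AlCl (2 equiv), CH2Cl2, −78 → −40 °C
Reagents that add atoms: none
Why: Me2AlCl binds the aldehyde oxygen, the terminal carbon C8 of the isopropenyl group attacks C9 and a hydrogen of the isopropenyl methyl passes to oxygen in a concerted ene process, after which the aluminium alkoxide loses methane and thereby removes the proton that could isomerise the new alkene. The closest precedent is the Me2AlCl-promoted type-two intramolecular carbonyl-ene cyclisation of 6-methylhept-6-enals to 3-methylenecyclohexanols. Ring A closes as a six-membered ring, exo with respect to the carbonyl group and with the tether on the central ene carbon C7, through a chair-like bicyclic transition state that forms C8–C9 and leaves the double bond exocyclic as C7=C14. The new stereocentre C9 is controlled by the C10 bromide, because the hydrogen transfer requires the aluminium-bound oxygen to be axial and the bromine should take the equatorial site anti to the incoming C8 (polar Felkin–Anh arrangement), which places oxygen and bromine cis. The step needs this facial selectivity at the aldehyde and retention of configuration at C10; the first rests on the chair just described and the second on the low temperature and on the flanking quaternary C11, which hinders enolisation. The silyl ether and the secondary chloride of ring B are inert to the Lewis acid at this temperature.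

Step 12
Reactants: 15 (2S,3S,6R,9S,10R)-10-bromo-2-chloro-3,11,11-trimethyl-7-methylidene-3-(triethylsilyloxy)spiro[5.5]undecan-9-ol
Product: 16 (2S,3S,6R,9S,10R)-10-bromo-2-chloro-3,11,11-trimethyl-7-methylidene-3-(triethylsilyloxy)spiro[5.5]undecan-9-yl acetate
Conditions: Ac2O, pyridine, DMAP (10 mol %), CH2Cl2, 0 → 25 °C
Reagents that add atoms: acetic anhydride CC(=O)OC(C)=O
Why: DMAP-catalysed acylation esterifies the axial secondary C9 alcohol, the only free hydroxyl, and the cis bromohydrin cannot close to an epoxide under these mildly basic conditions.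

Step 13
Reactants: 16 (2S,3S,6R,9S,10R)-10-bromo-2-chloro-3,11,11-trimethyl-7-methylidene-3-(triethylsilyloxy)spiro[5.5]undecan-9-yl acetate
Product: 17 (2S,3S,6R,9S,10R)-10-bromo-2-chloro-3-hydroxy-3,11,11-trimethyl-7-methylidenespiro[5.5]undecan-9-yl acetate
Conditions: HF·pyridine, pyridine, THF, 0 → 25 °C
Reagents that add atoms: none
Why: Buffered HF·pyridine cleaves the tertiary triethylsilyl ether by fluoride attack at silicon without affecting the acetate, the alkyl halides or the exocyclic alkene (fluoride desilylation).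

Step 14
Reactants: 17 (2S,3S,6R,9S,10R)-10-bromo-2-chloro-3-hydroxy-3,11,11-trimethyl-7-methylidenespiro[5.5]undecan-9-yl acetate
Product: 18 9-acetylisoobtusol [(2S,3S,6R,9S,10R)-3,10-dibromo-2-chloro-3,11,11-trimethyl-7-methylidenespiro[5.5]undecan-9-yl acetate]
Conditions: 1-bromo-N,N,2-trimethylprop-1-en-1-amine, CH2Cl2, 0 → 25 °C
Reagents that add atoms: 1-bromo-N,N,2-trimethylprop-1-en-1-amine CC(C)=C(Br)N(C)C
Why: The α-bromo enamine turns the tertiary alcohol into an alkoxy-iminium bromide without releasing HBr, ionisation is assisted by the anti-periplanar C2 chlorine, and bromide opens the bridged chloronium ion at the more substituted carbon C3 on the face the oxygen occupied, so C3 is substituted with retention and the acid-sensitive methylene is spared (deoxyhalogenation with neighbouring-group participation).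

Compound list
1 | (+)-trans-limonene 1,2-oxide [(1S,2R,4R)-1,2-epoxy-p-menth-8-ene] | CC(=C)[C@@H]1CC[C@]2(C)O[C@@H]2C1 | starting material
2 | (1S,2S,4R)-2-chloro-1-methyl-4-(prop-1-en-2-yl)cyclohexan-1-ol | CC(=C)[C@@H]1CC[C@](C)(O)[C@@H](Cl)C1 | intermediate
3 | {[(1S,2S,4R)-2-chloro-1-methyl-4-(prop-1-en-2-yl)cyclohexyl]oxy}triethylsilane | CC(=C)[C@@H]1CC[C@](C)(O[Si](CC)(CC)CC)[C@@H](Cl)C1 | intermediate
4 | ozonide (3-methyl-1,2,4-trioxolan-3-yl compound) of 3, epimers at the trioxolane carbon | CC2(OCOO2)[C@@H]1CC[C@](C)(O[Si](CC)(CC)CC)[C@@H](Cl)C1 | intermediate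
5 | 1-[(1R,3S,4S)-3-chloro-4-methyl-4-(triethylsilyloxy)cyclohexyl]ethan-1-one | CC(=O)[C@@H]1CC[C@](C)(O[Si](CC)(CC)CC)[C@@H](Cl)C1 | intermediate
6 | triethyl({(1S,2S)-2-chloro-1-methyl-4-[1-(trimethylsilyloxy)ethylidene]cyclohexyl}oxy)silane | CC(O[Si](C)(C)C)=C1CC[C@](C)(O[Si](CC)(CC)CC)[C@@H](Cl)C1 | intermediate
7 | 2-methylbut-3-yn-2-ol | CC(C)(O)C#C | starting material
8 | Co2(CO)6 complex of 2-methylbut-3-yn-2-ol | CC(C)(O)C12[Co]3(=C=O)(=C=O)(=C=O)[Co]1(=C=O)(=C=O)(=C=O)C23 | intermediate
9 | Co2(CO)6 complex of 1-[(1S,3S,4S)-3-chloro-4-methyl-1-(2-methylbut-3-yn-2-yl)-4-(triethylsilyloxy)cyclohexyl]ethan-1-one | CC(=O)[C@@]1(C(C)(C)C23[Co]4(=C=O)(=C=O)(=C=O)[Co]2(=C=O)(=C=O)(=C=O)C34)CC[C@](C)(O[Si](CC)(CC)CC)[C@@H](Cl)C1 | intermediate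
10 | 1-[(1S,3S,4S)-3-chloro-4-methyl-1-(2-methylbut-3-yn-2-yl)-4-(triethylsilyloxy)cyclohexyl]ethan-1-one | CC(=O)[C@@]1(C(C)(C)C#C)CC[C@](C)(O[Si](CC)(CC)CC)[C@@H](Cl)C1 | intermediate
11 | {[(1S,2S,4R)-2-chloro-1-methyl-4-(2-methylbut-3-yn-2-yl)-4-(prop-1-en-2-yl)cyclohexyl]oxy}triethylsilane | C=C(C)[C@@]1(C(C)(C)C#C)CC[C@](C)(O[Si](CC)(CC)CC)[C@@H](Cl)C1 | intermediate
12 | dicyclohexyl{(E)-3-[(1R,3S,4S)-3-chloro-4-methyl-1-(prop-1-en-2-yl)-4-(triethylsilyloxy)cyclohexyl]-3-methylbut-1-en-1-yl}borane | C=C(C)[C@@]1(C(C)(C)/C=C/B(C2CCCCC2)C2CCCCC2)CC[C@](C)(O[Si](CC)(CC)CC)[C@@H](Cl)C1 | intermediate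
13 | 3-[(1R,3S,4S)-3-chloro-4-methyl-1-(prop-1-en-2-yl)-4-(triethylsilyloxy)cyclohexyl]-3-methylbutanal | O=CCC(C)(C)[C@]1(C(C)=C)CC[C@](C)(O[Si](CC)(CC)CC)[C@@H](Cl)C1 | intermediate
14 | (2R)-2-bromo-3-[(1R,3S,4S)-3-chloro-4-methyl-1-(prop-1-en-2-yl)-4-(triethylsilyloxy)cyclohexyl]-3-methylbutanal | O=C[C@H](Br)C(C)(C)[C@]1(C(C)=C)CC[C@](C)(O[Si](CC)(CC)CC)[C@@H](Cl)C1 | intermediate
15 | (2S,3S,6R,9S,10R)-10-bromo-2-chloro-3,11,11-trimethyl-7-methylidene-3-(triethylsilyloxy)spiro[5.5]undecan-9-ol | C=C1C[C@H](O)[C@H](Br)C(C)(C)[C@@]12CC[C@](C)(O[Si](CC)(CC)CC)[C@@H](Cl)C2 | intermediate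
16 | (2S,3S,6R,9S,10R)-10-bromo-2-chloro-3,11,11-trimethyl-7-methylidene-3-(triethylsilyloxy)spiro[5.5]undecan-9-yl acetate | C=C1C[C@H](OC(C)=O)[C@H](Br)C(C)(C)[C@@]12CC[C@](C)(O[Si](CC)(CC)CC)[C@@H](Cl)C2 | intermediate
17 | (2S,3S,6R,9S,10R)-10-bromo-2-chloro-3-hydroxy-3,11,11-trimethyl-7-methylidenespiro[5.5]undecan-9-yl acetate | C=C1C[C@H](OC(C)=O)[C@H](Br)C(C)(C)[C@@]12CC[C@](C)(O)[C@@H](Cl)C2 | intermediate
18 | 9-acetylisoobtusol [(2S,3S,6R,9S,10R)-3,10-dibromo-2-chloro-3,11,11-trimethyl-7-methylidenespiro[5.5]undecan-9-yl acetate] | C=C1C[C@H](OC(C)=O)[C@H](Br)C(C)(C)[C@@]12CC[C@](C)(Br)[C@@H](Cl)C2 | target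

Total step count: 14. Longest linear sequence: 13 steps (1 to 18 through steps 1–4 and 6–14); step 5 is a one-step branch that turns 7 into 8.

Steps most likely to fail

Step 11 (key step). The closure may take place on the other face of the aluminium-bound aldehyde, through the chair with axial bromine, and then deliver the C9 epimer with oxygen trans to bromine. The fallback sets out from 14 and returns at 15. The closure is run as before and the epimeric alcohol (2S,3S,6R,9R,10R)-10-bromo-2-chloro-3,11,11-trimethyl-7-methylidene-3-(triethylsilyloxy)spiro[5.5]undecan-9-ol F1 is oxidised with Dess–Martin periodinane (NaHCO3, CH2Cl2, 0 °C) to the bromo ketone (2S,3S,6R,10R)-10-bromo-2-chloro-3,11,11-trimethyl-7-methylidene-3-(triethylsilyloxy)spiro[5.5]undecan-9-one F2. LiBH(s-Bu)3 (THF, −78 °C) should then attack C9 from the equatorial side, away from the axial C11 methyl, and give the axial alcohol 15.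

Step 6. The crowded cluster cation may lose a proton to an enyne complex faster than it forms the bond between two fully substituted carbons, and the preference for the upper face of the enol silane may be incomplete. The fallback sets out from 6 and returns at 13. It replaces the cobalt cation by a small free tertiary cation, which answers the crowding; the facial preference rests on the same chair, so the fallback does not by itself correct face selectivity. Compound 6 and 1,3-dichloro-3-methylbutane (CC(C)(Cl)CCCl) with ZnCl2 (10 mol %) in CH2Cl2 at 0 °C (Lewis-acid-mediated α-tert-alkylation of the enol silane) should give 1-[(1S,3S,4S)-3-chloro-1-(4-chloro-2-methylbutan-2-yl)-4-methyl-4-(triethylsilyloxy)cyclohexyl]ethan-1-one F3. The zinc–titanium methylenation of step 8 converts it into {[(1S,2S,4R)-2-chloro-4-(4-chloro-2-methylbutan-2-yl)-1-methyl-4-(prop-1-en-2-yl)cyclohexyl]oxy}triethylsilane F4. Kornblum oxidation of the primary chloride (DMSO, NaHCO3, 120 °C) then gives aldehyde 13.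

Step 14. The bridged cation may lose a proton (elimination towards C4 or the C3 methyl) or be captured by the C7 methylene before bromide arrives. The fallback sets out from 17 and returns at 18, and it masks the alkene so that classical protic conditions can be used. Pyridinium tribromide (CH2Cl2, −20 °C) adds bromine to the methylene and gives 7,10-dibromo-7-(bromomethyl)-2-chloro-3-hydroxy-3,11,11-trimethylspiro[5.5]undecan-9-yl acetate F5 (other centres as in 17, epimers at C7). Me3SiBr (CH2Cl2, 0 °C) then exchanges the tertiary hydroxyl, again with chlorine participation, to 3,7,10-tribromo-7-(bromomethyl)-2-chloro-3,11,11-trimethylspiro[5.5]undecan-9-yl acetate F6 (other centres as in 18). NaI in acetone removes the vicinal dibromide and restores the methylene of 18; the trans bromochloride and the β-acetoxy bromide should react far more slowly with iodide.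

Further compounds
F1 | step 11 | (2S,3S,6R,9R,10R)-10-bromo-2-chloro-3,11,11-trimethyl-7-methylidene-3-(triethylsilyloxy)spiro[5.5]undecan-9-ol | C=C1C[C@@H](O)[C@H](Br)C(C)(C)[C@@]12CC[C@](C)(O[Si](CC)(CC)CC)[C@@H](Cl)C2
F2 | step 11 | (2S,3S,6R,10R)-10-bromo-2-chloro-3,11,11-trimethyl-7-methylidene-3-(triethylsilyloxy)spiro[5.5]undecan-9-one | C=C1CC(=O)[C@H](Br)C(C)(C)[C@@]12CC[C@](C)(O[Si](CC)(CC)CC)[C@@H](Cl)C2
F3 | step 6 | 1-[(1S,3S,4S)-3-chloro-1-(4-chloro-2-methylbutan-2-yl)-4-methyl-4-(triethylsilyloxy)cyclohexyl]ethan-1-one | CC(=O)[C@@]1(C(C)(C)CCCl)CC[C@](C)(O[Si](CC)(CC)CC)[C@@H](Cl)C1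
F4 | step 6 | {[(1S,2S,4R)-2-chloro-4-(4-chloro-2-methylbutan-2-yl)-1-methyl-4-(prop-1-en-2-yl)cyclohexyl]oxy}triethylsilane | C=C(C)[C@@]1(C(C)(C)CCCl)CC[C@](C)(O[Si](CC)(CC)CC)[C@@H](Cl)C1
F5 | step 14 | 7,10-dibromo-7-(bromomethyl)-2-chloro-3-hydroxy-3,11,11-trimethylspiro[5.5]undecan-9-yl acetate (other centres as in 17) | BrCC1(Br)C[C@H](OC(C)=O)[C@H](Br)C(C)(C)[C@@]12CC[C@](C)(O)[C@@H](Cl)C2
F6 | step 14 | 3,7,10-tribromo-7-(bromomethyl)-2-chloro-3,11,11-trimethylspiro[5.5]undecan-9-yl acetate (other centres as in 18) | BrCC1(Br)C[C@H](OC(C)=O)[C@H](Br)C(C)(C)[C@@]12CC[C@](C)(Br)[C@@H](Cl)C2
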